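## Retrosynthetic overview

1. The target comes from global O-debenzylation of a tetrabenzyl flavonol. That flavonol comes from C3-hydroxylation of the flavone, which comes from oxidative closure of ring C in a 2'-hydroxychalcone.
2. Key C–C disconnection is the chalcone Cα–Cβ bond. It is made by an intermolecular Claisen–Schmidt aldol condensation of 2-hydroxy-4,6-bis(benzyloxy)acetophenone (ring A) with an enantiopure (2R,3R)-benzodioxane-6-carbaldehyde (rings B, D, E).
3. Dioxane ring D is closed by intramolecular Pd-catalysed aryl C–O coupling (retention) of a syn 1-aryl-2-(2-bromoaryloxy)propane-1,3-diol.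
4. Both stereocentres are set by an Evans syn aldol of an (aryloxy)acetyl (S)-oxazolidinone with O-benzylvanillin.
5. Ring order: dioxane ring D first, pyranone ring C last. Rings A, B and E are bought as arenes.

Assumption: the SMILES is read as trans-(2R,3R) at the benzodioxane (10R,11R in flavonolignan numbering), and O-benzylvanillin is bought rather than made from vanillin.

## Route

Step 1
Reactants: 1 methyl 3-bromo-4-hydroxybenzoate; 2 tert-butyl bromoacetate
Product: 3 methyl 3-bromo-4-(2-tert-butoxy-2-oxoethoxy)benzoate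
Conditions: K2CO3 (1.5 equiv), DMF, rt, 12 h
Reagents that add atoms: none
Why: Williamson ether synthesis, in which the acidic phenol is the only nucleophile and displaces the carbonyl-activated primary bromide by SN2, fixing the future ring D oxygen para to the ester and the bromine meta to it.

Step 2
Reactants: 3 tert-butyl ester
Product: 4 [2-bromo-4-(methoxycarbonyl)phenoxy]acetic acid
Conditions: TFA/CH2Cl2 1:2, rt, 3 h
Reagents that add atoms: none
Why: Acidolysis of the tert-butyl ester (loss of the tert-butyl cation as isobutene) frees only this acid, because methyl ester, aryl ether and aryl bromide are inert to TFA.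

Step 3
Reactants: 4 aryloxyacetic acid; 5 (S)-4-benzyl-1,3-oxazolidin-2-one
Product: 7 methyl 4-{2-[(4S)-4-benzyl-2-oxo-1,3-oxazolidin-3-yl]-2-oxoethoxy}-3-bromobenzoate, via mixed pivalic anhydride 6 (not isolated)
Conditions: PivCl (1.1 equiv), Et3N (2.5 equiv), THF, −20 °C, 1 h; then LiCl (1.1 equiv), 5, −20 °C → rt
Reagents that add atoms: none
Why: Mixed-anhydride N-acylation, in which the LiCl-activated oxazolidinone attacks the unhindered aryloxyacetyl carbonyl of 6 rather than the pivaloyl carbonyl, and the auxiliary stereocentre is not involved.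

Step 4
Reactants: 7 aryloxyacetyl imide; 8 4-(benzyloxy)-3-methoxybenzaldehyde (O-benzylvanillin)
Product: 11 methyl 4-{[(1R,2S)-1-[4-(benzyloxy)-3-methoxyphenyl]-3-[(4S)-4-benzyl-2-oxo-1,3-oxazolidin-3-yl]-1-hydroxy-3-oxopropan-2-yl]oxy}-3-bromobenzoate, via Z-dibutylboron enolate 9 (not isolated), via dibutylboron aldolate 10 (not isolated)
Conditions: Bu2BOTf (1.2 equiv), iPr2NEt (1.4 equiv), CH2Cl2, −78 → 0 °C; 8, −78 → 0 °C; then pH 7 buffer, MeOH, 30% H2O2, 0 °C
Reagents that add atoms: none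
Why: Evans syn aldol, in which the Z-boron enolate adds to the non-enolisable aldehyde through a Zimmerman–Traxler chair on the face away from the benzyl group of the (S)-auxiliary, setting the aryloxy carbon (S) and the carbinol carbon (R) together as the syn pair, with minor diastereomers removed by chromatography.

Step 5
Reactants: 11 syn aldol adduct
Product: 12 methyl 4-{[(1R,2R)-1-[4-(benzyloxy)-3-methoxyphenyl]-1,3-dihydroxypropan-2-yl]oxy}-3-bromobenzoate
Conditions: NaBH4 (4 equiv), THF/H2O 4:1, 0 °C → rt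
Reagents that add atoms: none
Why: Reductive cleavage of the activated exocyclic imide carbonyl by borohydride gives the primary alcohol and returns the auxiliary, leaves the aromatic methyl ester alone, and changes only the descriptor of C2 (S to R by priority change), not its geometry.

Step 6
Reactants: 12 diol
Product: 13 methyl 4-{[(1R,2R)-1-[4-(benzyloxy)-3-methoxyphenyl]-3-[(tert-butyldiphenylsilyl)oxy]-1-hydroxypropan-2-yl]oxy}-3-bromobenzoate
Conditions: TBDPSCl (1.05 equiv), imidazole (2.2 equiv), CH2Cl2, 0 °C → rt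
Reagents that add atoms: tert-butyldiphenylsilyl chloride CC(C)(C)[Si](Cl)(c1ccccc1)c1ccccc1
Why: Sterically controlled silylation, in which the bulky chlorosilane reacts only at the primary hydroxyl, blocking the alternative six-membered ring closure through that oxygen with a group that migrates reluctantly.

Step 7
Reactants: 13 bromo alcohol
Product: 14 methyl (2R,3R)-3-[4-(benzyloxy)-3-methoxyphenyl]-2-{[(tert-butyldiphenylsilyl)oxy]methyl}-2,3-dihydro-1,4-benzodioxine-6-carboxylate
Conditions: Pd(OAc)2 (5 mol %), 2-(di-tert-butylphosphino)-1,1'-binaphthyl (6 mol %), Cs2CO3 (1.5 equiv), toluene, 70 °C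
Reagents that add atoms: none
Why: Buchwald-type intramolecular C–O coupling, in which zerovalent palladium inserts into the C–Br bond, the alkoxide binds and the bulky ligand drives reductive elimination, so no bond at either stereocentre is broken and the syn (1R,2R) pair becomes the trans-(2R,3R)-dioxane with retention.

Step 8
Reactants: 14 silyl ether
Product: 15 methyl (2R,3R)-3-[4-(benzyloxy)-3-methoxyphenyl]-2-(hydroxymethyl)-2,3-dihydro-1,4-benzodioxine-6-carboxylate
Conditions: Bu4NF (1.2 equiv), AcOH (1.2 equiv), THF, 0 °C → rt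
Reagents that add atoms: none
Why: Fluoride-driven desilylation (formation of the strong Si–F bond) under buffered conditions leaves ester, benzyl ether and ring D untouched.

Step 9
Reactants: 15 primary alcohol
Product: 16 methyl (2R,3R)-3-[4-(benzyloxy)-3-methoxyphenyl]-2-[(benzyloxy)methyl]-2,3-dihydro-1,4-benzodioxine-6-carboxylate
Conditions: NaH (1.3 equiv), BnBr (1.3 equiv), Bu4NI (cat.), DMF, 0 °C → rt
Reagents that add atoms: benzyl bromide BrCc1ccccc1
Why: Williamson benzylation of what is now the only hydroxyl installs a group that survives KOH, hot I2/DMSO and DMDO and leaves with the phenolic benzyl ethers at the end.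

Step 10
Reactants: 16 methyl ester
Product: 17 {(2R,3R)-3-[4-(benzyloxy)-3-methoxyphenyl]-2-[(benzyloxy)methyl]-2,3-dihydro-1,4-benzodioxin-6-yl}methanol
Conditions: LiAlH4 (1.2 equiv), THF, 0 °C; Fieser work-up
Reagents that add atoms: none
Why: Hydride reduction of the only carbonyl group goes fully to the benzylic alcohol, which is more dependable than a partial reduction to the aldehyde.

Step 11
Reactants: 17 benzylic alcohol
Product: 18 (2R,3R)-3-[4-(benzyloxy)-3-methoxyphenyl]-2-[(benzyloxy)methyl]-2,3-dihydro-1,4-benzodioxine-6-carbaldehyde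
Conditions: activated MnO2 (15 equiv), CH2Cl2, rt
Reagents that add atoms: none
Why: Heterogeneous MnO2 oxidation is selective for benzylic alcohols, stops at the aldehyde and is neutral, so ethers and stereocentres are unaffected.

Step 12
Reactants: 19 2,4,6-trihydroxyacetophenone
Product: 20 1-[2,4-bis(benzyloxy)-6-hydroxyphenyl]ethanone
Conditions: BnBr (2.1 equiv), K2CO3 (2.2 equiv), DMF, rt → 50 °C
Reagents that add atoms: benzyl bromide BrCc1ccccc1
Why: Regioselective Williamson alkylation, in which one ortho hydroxyl stays hydrogen-bonded to the ketone and is much less nucleophilic, so alkylation stops at the dibenzyl ether.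

Step 13
Reactants: 18 benzodioxane aldehyde; 20 dibenzyl acetophenone
Product: 22 (E)-1-[2,4-bis(benzyloxy)-6-hydroxyphenyl]-3-{(2R,3R)-3-[4-(benzyloxy)-3-methoxyphenyl]-2-[(benzyloxy)methyl]-2,3-dihydro-1,4-benzodioxin-6-yl}prop-2-en-1-one, via β-hydroxy ketone 21 (not isolated)
Conditions: KOH (50% aq, 10 equiv), EtOH/THF 2:1, rt, 48 h; then 1 M HCl
Reagents that add atoms: none
Why: Claisen–Schmidt crossed aldol condensation, in which only 20 can enolise and only 18 is an aldehyde, so the enolate adds to the formyl group to give 21 and E1cB loss of water gives the E-enone, while ring D has no acidic hydrogen and no free phenol on ring E through which base could open it.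

Step 14
Reactants: 22 chalcone
Product: 24 5,7-bis(benzyloxy)-2-{(2R,3R)-3-[4-(benzyloxy)-3-methoxyphenyl]-2-[(benzyloxy)methyl]-2,3-dihydro-1,4-benzodioxin-6-yl}-4H-chromen-4-one, via flavanone 23 (not isolated)
Conditions: I2 (10 mol %), DMSO, 130 °C, 3 h; aq Na2S2O3
Reagents that add atoms: none
Why: Iodine-catalysed oxidative cyclisation, in which oxa-Michael closure gives flavanone 23, α-iodination and loss of HI aromatise ring C and DMSO reoxidises HI, so the transient flavanone stereocentre is erased and the aurone pathway of peroxide methods on 6'-alkoxychalcones is avoided.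

Step 15
Reactants: 24 flavone
Product: 26 5,7-bis(benzyloxy)-3-hydroxy-2-{(2R,3R)-3-[4-(benzyloxy)-3-methoxyphenyl]-2-[(benzyloxy)methyl]-2,3-dihydro-1,4-benzodioxin-6-yl}-4H-chromen-4-one, via flavone 2,3-epoxide 25 (not isolated)
Conditions: DMDO (ca. 0.07 M in acetone, 3 equiv), CH2Cl2, 0 °C → rt; then p-TsOH·H2O (cat.), CH2Cl2, rt
Reagents that add atoms: dimethyldioxirane CC1(C)OO1
Why: Neutral electrophilic epoxidation of the enol-ether-like C2=C3 bond followed by acid-catalysed epoxide-to-enol isomerisation (C2–O opening, loss of H3) restores the aromatic pyranone as the 3-hydroxyflavone, and both new centres of 25 vanish.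

Step 16
Reactants: 26 tetrabenzyl flavonol
Product: 27 2,3-dehydrosilybin A
Conditions: H2 (1 atm), Pd(OH)2/C (20 wt %), THF/MeOH 1:1, rt, stopped at full conversion
Reagents that add atoms: none
Why: Catalytic hydrogenolysis removes the three phenolic and one primary benzyl ether under neutral conditions, while the hindered secondary benzylic C–O bond within ring D and the aromatic pyranone react much more slowly, so the (2R,3R) centres are kept.

## Compound list

1 | methyl 3-bromo-4-hydroxybenzoate | COC(=O)c1ccc(O)c(Br)c1 | starting material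
2 | tert-butyl bromoacetate | CC(C)(C)OC(=O)CBr | starting material
3 | methyl 3-bromo-4-(2-tert-butoxy-2-oxoethoxy)benzoate | COC(=O)c1ccc(OCC(=O)OC(C)(C)C)c(Br)c1 | intermediate
4 | [2-bromo-4-(methoxycarbonyl)phenoxy]acetic acid | COC(=O)c1ccc(OCC(=O)O)c(Br)c1 | intermediate
5 | (S)-4-benzyl-1,3-oxazolidin-2-one | O=C1N[C@@H](Cc2ccccc2)CO1 | starting material
6 | mixed anhydride of 4 and pivalic acid (not isolated) | COC(=O)c1ccc(OCC(=O)OC(=O)C(C)(C)C)c(Br)c1 | intermediate
7 | methyl 4-{2-[(4S)-4-benzyl-2-oxo-1,3-oxazolidin-3-yl]-2-oxoethoxy}-3-bromobenzoate | COC(=O)c1ccc(OCC(=O)N2[C@@H](Cc3ccccc3)COC2=O)c(Br)c1 | intermediate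
8 | 4-(benzyloxy)-3-methoxybenzaldehyde | COc1cc(C=O)ccc1OCc1ccccc1 | starting material
9 | Z-dibutylboron enolate of 7 (not isolated) | CCCCB(CCCC)O/C(=C\Oc1ccc(C(=O)OC)cc1Br)N1[C@@H](Cc2ccccc2)COC1=O | intermediate
10 | O-dibutylboryl derivative of 11 (not isolated) | COC(=O)c1ccc(O[C@@H]([C@H](OB(CCCC)CCCC)c2ccc(OCc3ccccc3)c(OC)c2)C(=O)N2[C@@H](Cc3ccccc3)COC2=O)c(Br)c1 | intermediate
11 | Evans syn aldol adduct, carbinol carbon R, aryloxy carbon S, auxiliary S | COC(=O)c1ccc(O[C@@H]([C@H](O)c2ccc(OCc3ccccc3)c(OC)c2)C(=O)N2[C@@H](Cc3ccccc3)COC2=O)c(Br)c1 | intermediate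
12 | methyl 4-{[(1R,2R)-1-[4-(benzyloxy)-3-methoxyphenyl]-1,3-dihydroxypropan-2-yl]oxy}-3-bromobenzoate | COC(=O)c1ccc(O[C@@H]([C@H](O)c2ccc(OCc3ccccc3)c(OC)c2)CO)c(Br)c1 | intermediate
13 | primary TBDPS ether of 12, (1R,2R) | COC(=O)c1ccc(O[C@@H]([C@H](O)c2ccc(OCc3ccccc3)c(OC)c2)CO[Si](c2ccccc2)(c2ccccc2)C(C)(C)C)c(Br)c1 | intermediate
14 | methyl (2R,3R)-3-[4-(benzyloxy)-3-methoxyphenyl]-2-{[(tert-butyldiphenylsilyl)oxy]methyl}-2,3-dihydro-1,4-benzodioxine-6-carboxylate | COc1cc([C@H]2Oc3cc(C(=O)OC)ccc3O[C@@H]2CO[Si](c2ccccc2)(c2ccccc2)C(C)(C)C)ccc1OCc1ccccc1 | intermediate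
15 | methyl (2R,3R)-3-[4-(benzyloxy)-3-methoxyphenyl]-2-(hydroxymethyl)-2,3-dihydro-1,4-benzodioxine-6-carboxylate | COc1cc([C@H]2Oc3cc(C(=O)OC)ccc3O[C@@H]2CO)ccc1OCc1ccccc1 | intermediate
16 | methyl (2R,3R)-3-[4-(benzyloxy)-3-methoxyphenyl]-2-[(benzyloxy)methyl]-2,3-dihydro-1,4-benzodioxine-6-carboxylate | COc1cc([C@H]2Oc3cc(C(=O)OC)ccc3O[C@@H]2COCc2ccccc2)ccc1OCc1ccccc1 | intermediate
17 | {(2R,3R)-3-[4-(benzyloxy)-3-methoxyphenyl]-2-[(benzyloxy)methyl]-2,3-dihydro-1,4-benzodioxin-6-yl}methanol | COc1cc([C@H]2Oc3cc(CO)ccc3O[C@@H]2COCc2ccccc2)ccc1OCc1ccccc1 | intermediate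
18 | (2R,3R)-3-[4-(benzyloxy)-3-methoxyphenyl]-2-[(benzyloxy)methyl]-2,3-dihydro-1,4-benzodioxine-6-carbaldehyde | COc1cc([C@H]2Oc3cc(C=O)ccc3O[C@@H]2COCc2ccccc2)ccc1OCc1ccccc1 | intermediate
19 | 2,4,6-trihydroxyacetophenone | CC(=O)c1c(O)cc(O)cc1O | starting material
20 | 1-[2,4-bis(benzyloxy)-6-hydroxyphenyl]ethanone | CC(=O)c1c(O)cc(OCc2ccccc2)cc1OCc1ccccc1 | intermediate
21 | β-hydroxy ketone from 18 and 20, both carbinol epimers (not isolated) | COc1cc([C@H]2Oc3cc(C(O)CC(=O)c4c(O)cc(OCc5ccccc5)cc4OCc4ccccc4)ccc3O[C@@H]2COCc2ccccc2)ccc1OCc1ccccc1 | intermediate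
22 | (E)-2'-hydroxy-4',6'-bis(benzyloxy)chalcone carrying the (2R,3R)-benzodioxane | COc1cc([C@H]2Oc3cc(/C=C/C(=O)c4c(O)cc(OCc5ccccc5)cc4OCc4ccccc4)ccc3O[C@@H]2COCc2ccccc2)ccc1OCc1ccccc1 | intermediate
23 | 5,7-bis(benzyloxy)flavanone, both epimers at ring C (not isolated) | COc1cc([C@H]2Oc3cc(C4CC(=O)c5c(OCc6ccccc6)cc(OCc6ccccc6)cc5O4)ccc3O[C@@H]2COCc2ccccc2)ccc1OCc1ccccc1 | intermediate
24 | 5,7-bis(benzyloxy)flavone carrying the (2R,3R)-benzodioxane | COc1cc([C@H]2Oc3cc(-c4cc(=O)c5c(OCc6ccccc6)cc(OCc6ccccc6)cc5o4)ccc3O[C@@H]2COCc2ccccc2)ccc1OCc1ccccc1 | intermediate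
25 | 2,3-epoxide of flavone 24, both faces (not isolated) | COc1cc([C@H]2Oc3cc(C46OC4C(=O)c4c(OCc7ccccc7)cc(OCc7ccccc7)cc4O6)ccc3O[C@@H]2COCc2ccccc2)ccc1OCc1ccccc1 | intermediate
26 | 5,7-bis(benzyloxy)-3-hydroxyflavone carrying the (2R,3R)-benzodioxane (tetrabenzyl 2,3-dehydrosilybin A) | COc1cc([C@H]2Oc3cc(-c4oc5cc(OCc6ccccc6)cc(OCc6ccccc6)c5c(=O)c4O)ccc3O[C@@H]2COCc2ccccc2)ccc1OCc1ccccc1 | intermediate
27 | 2,3-dehydrosilybin A | COc1cc([C@H]2Oc3cc(-c4oc5cc(O)cc(O)c5c(=O)c4O)ccc3O[C@@H]2CO)ccc1O | target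

## Step count and risks

Total steps: 16. Longest linear sequence: 15 (steps 1–11 and 13–16). Step 12 is the one-step side branch.

**Step 7 (highest risk).** The palladium alkoxide of a secondary benzylic alcohol can undergo β-hydride elimination to the aryl ketone with loss of bromine.
- The fallback reverses the polarity of the ring closure, making the arene oxygen the nucleophile and the benzylic carbon the electrophile. It sets out from 13 and comes back at 14.
- Miyaura borylation of 13 (B2pin2, Pd(dppf)Cl2, KOAc, dioxane, 80 °C) gives the aryl pinacol boronate F1.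
- NaBO3·4H2O in THF/H2O converts this into the free phenol F2.
- Catalytic camphorsulfonic acid in CH2Cl2 over 4 Å sieves (0 °C to rt) ionises the electron-rich benzylic alcohol.
- The phenol captures the p-alkoxybenzyl cation anti to the substituent on the untouched C2 centre, giving the more stable trans-dioxane 14.

**Step 15.** DMDO may attack the electron-rich arenes or the benzylic C–H bonds of five ethers before the deactivated enone is consumed.
- The fallback makes C3 the nucleophile instead of oxidising the alkene. It sets out from 24 and comes back at 26.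
- LiN(iPr)2 in THF at −78 °C deprotonates C3 to give the 3-lithioflavone F8.
- B(OMe)3 traps this as the dimethyl flavon-3-ylboronate F9.
- H2O2/AcOH oxidises the C–B bond to the 3-hydroxyl of 26.

**Step 14.** HI generated at 130 °C may strip the 5-O-benzyl group or erode material through opening of ring D.
- The fallback builds ring C at the dihydroflavonol level and bypasses both 24 and DMDO. It sets out from 20 (joined again with 18) and comes back at 26.
- MOMCl and NaH in DMF at 0 °C cap the chelated phenol to give 2-(methoxymethoxy)-4,6-bis(benzyloxy)acetophenone F3.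
- The same KOH aldol condensation with 18 gives the 2'-O-MOM chalcone F4.
- Weitz–Scheffer epoxidation (30% H2O2, 2 M NaOH, MeOH/THF) gives the trans-epoxy ketone F5 from both faces.
- HCl in MeOH/THF at 50 °C removes the MOM group, and the freed phenol opens the epoxide at its benzylic carbon (6-endo) to give the trans-3-hydroxyflavanone F6.
- Dess–Martin periodinane in CH2Cl2 oxidises the carbinol to the flavan-3,4-dione F7, which tautomerises on work-up to flavonol 26. The ring C stereoisomers therefore converge.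

Further compounds
F1 | step 7 | pinacol boronate replacing Br in 13, (1R,2R) | COC(=O)c1ccc(O[C@@H]([C@H](O)c2ccc(OCc3ccccc3)c(OC)c2)CO[Si](c2ccccc2)(c2ccccc2)C(C)(C)C)c(B2OC(C)(C)C(C)(C)O2)c1
F2 | step 7 | phenol replacing Br in 13, (1R,2R) | COC(=O)c1ccc(O[C@@H]([C@H](O)c2ccc(OCc3ccccc3)c(OC)c2)CO[Si](c2ccccc2)(c2ccccc2)C(C)(C)C)c(O)c1
F3 | step 14 | 1-[2,4-bis(benzyloxy)-6-(methoxymethoxy)phenyl]ethanone | CC(=O)c1c(OCOC)cc(OCc2ccccc2)cc1OCc1ccccc1
F4 | step 14 | (E)-2'-O-MOM chalcone carrying the (2R,3R)-benzodioxane | COc1cc([C@H]2Oc3cc(/C=C/C(=O)c4c(OCOC)cc(OCc5ccccc5)cc4OCc4ccccc4)ccc3O[C@@H]2COCc2ccccc2)ccc1OCc1ccccc1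
F5 | step 14 | trans-epoxy ketone of F4, both faces | COc1cc([C@H]2Oc3cc(C4OC4C(=O)c4c(OCOC)cc(OCc5ccccc5)cc4OCc4ccccc4)ccc3O[C@@H]2COCc2ccccc2)ccc1OCc1ccccc1
F6 | step 14 | trans-5,7-bis(benzyloxy)-3-hydroxyflavanone, both ring C antipodes | COc1cc([C@H]2Oc3cc(C4Oc5cc(OCc6ccccc6)cc(OCc6ccccc6)c5C(=O)C4O)ccc3O[C@@H]2COCc2ccccc2)ccc1OCc1ccccc1
F7 | step 14 | 5,7-bis(benzyloxy)flavan-3,4-dione | COc1cc([C@H]2Oc3cc(C4Oc5cc(OCc6ccccc6)cc(OCc6ccccc6)c5C(=O)C4=O)ccc3O[C@@H]2COCc2ccccc2)ccc1OCc1ccccc1
F8 | step 15 | 3-lithio derivative of flavone 24 | COc1cc([C@H]2Oc3cc(-c4oc5cc(OCc6ccccc6)cc(OCc6ccccc6)c5c(=O)c4[Li])ccc3O[C@@H]2COCc2ccccc2)ccc1OCc1ccccc1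
F9 | step 15 | dimethyl boronate at C3 of flavone 24 | COc1cc([C@H]2Oc3cc(-c4oc5cc(OCc6ccccc6)cc(OCc6ccccc6)c5c(=O)c4B(OC)OC)ccc3O[C@@H]2COCc2ccccc2)ccc1OCc1ccccc1
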